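**Retrosynthetic overview**

1. Kazinol D (24, achiral) ⇐ methanolysis of three aryl esters ⇐ chroman 23. The dihydropyran ring on ring B is cut at C4–C3 and O1–C2 into o-quinone methide 22 and 2-methylpropene (hetero-Diels–Alder).
2. Enabling feature: in ring B the ring oxygen O1 (on C8a) is ortho to the benzylic carbon C4 (on C4a), so O1–C8a–C4a–C4 is a latent 1-oxadiene. C2 with its two methyl groups plus C3 is exactly 2-methylpropene, and the polarised [4+2] puts O1 on the tertiary carbon.
3. The quinone methide is released from a salicyl alcohol that travels through the route as a 2,2-dimethyl-4H-1,3-benzodioxin (from 2,3-dihydroxybenzaldehyde). This temporary ring ties O1 to C4, differentiates the two catechol oxygens and steers two halogenations (C5 para to O8, C6 para to O1).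
4. The 1,3-diarylpropane comes from a B-alkyl Suzuki–Miyaura union of a ring B allyl arene (C5 prenyl by Grignard/copper, C6 allyl by Suzuki) with a ring A aryl bromide whose 1,1-dimethylallyl group is set by aromatic Claisen rearrangement.
5. Ring order: both arenes are bought; the temporary dioxin ring is made in step 2 and opened in step 12; the pyran ring is the only ring of the target that is built, in step 13.

Key step: step 13

Remark: Kazinol D has no stereocentre and no configured double bond, so no stereocontrol is needed. Ring B carries chroman numbering (O1, C2, C3, C4, C4a, C5–C8, C8a) throughout, and its benzodioxin precursors use the same numbers.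

**Route**

Step 1
Reactants: 1 2,3-dihydroxybenzaldehyde
Product: 2 3-(hydroxymethyl)benzene-1,2-diol
Conditions: NaBH4, MeOH, 0 °C; aq. NH4Cl work-up
Reagents that add atoms: none
Why: Borohydride reduction of an aryl aldehyde brings the future C4 to the alcohol oxidation level needed later for quinone methide release, and the phenols are untouched.

Step 2
Reactants: 2 3-(hydroxymethyl)benzene-1,2-diol
Product: 3 2,2-dimethyl-4H-1,3-benzodioxin-8-ol
Conditions: 2,2-dimethoxypropane, TsOH·H2O (2 mol %), acetone, rt
Reagents that add atoms: 2,2-dimethoxypropane, COC(C)(C)OC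
Why: Acid-catalysed transketalisation should form the six-membered salicyl-alcohol acetonide much faster than the strained five-membered catechol ketal, so O1 and C4 are tied in a temporary ring and only the O8 phenol stays free.

Step 3
Reactants: 3 2,2-dimethyl-4H-1,3-benzodioxin-8-ol
Product: 4 5-iodo-2,2-dimethyl-4H-1,3-benzodioxin-8-ol
Conditions: N-iodosuccinimide (1.0 equiv), TsOH·H2O (5 mol %), MeCN, −10 °C → rt, dark
Reagents that add atoms: N-iodosuccinimide, O=C1CCC(=O)N1I
Why: Electrophilic aromatic iodination is directed by the free phenol to its open para position C5, with the ortho site C7 held back by low temperature and one equivalent of reagent.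

Step 4
Reactants: 4 5-iodo-2,2-dimethyl-4H-1,3-benzodioxin-8-ol
Product: 5 5-iodo-2,2-dimethyl-4H-1,3-benzodioxin-8-yl pivalate
Conditions: pivaloyl chloride, Et3N, DMAP (cat.), CH2Cl2, 0 °C → rt
Reagents that add atoms: pivaloyl chloride, CC(C)(C)C(=O)Cl
Why: DMAP-catalysed O-acylation turns the phenol into a weakly donating, organometallic-tolerant pivalate, so that the ring oxygen O1 becomes the controlling director in the next step.

Step 5
Reactants: 5 5-iodo-2,2-dimethyl-4H-1,3-benzodioxin-8-yl pivalate
Product: 6 6-bromo-5-iodo-2,2-dimethyl-4H-1,3-benzodioxin-8-yl pivalate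
Conditions: N-bromosuccinimide (1.05 equiv), TsOH·H2O (5 mol %), MeCN, rt → 40 °C, dark
Reagents that add atoms: N-bromosuccinimide, O=C1CCC(=O)N1Br
Why: In this electrophilic aromatic bromination the ether oxygen O1 is the strongest donor and directs para to C6, whereas C7 is only ortho to the ester oxygen.

Step 6
Reactants: 6 6-bromo-5-iodo-2,2-dimethyl-4H-1,3-benzodioxin-8-yl pivalate; 7 prenyl bromide (1-bromo-3-methylbut-2-ene)
Product: 9 6-bromo-2,2-dimethyl-5-(3-methylbut-2-en-1-yl)-4H-1,3-benzodioxin-8-yl pivalate, via arylmagnesium chloride 8 (not isolated)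
Conditions: i-PrMgCl·LiCl (1.05 equiv), THF, −40 °C; then CuBr·SMe2 (10 mol %), 7, −40 → 0 °C
Reagents that add atoms: none
Why: Iodine–magnesium exchange is much faster at C–I than at C–Br and tolerates the pivalate at −40 °C, and copper-catalysed allylic substitution of the primary bromide by the aryl Grignard reagent should give the linear prenyl arene.

Step 7
Reactants: 9 6-bromo-2,2-dimethyl-5-(3-methylbut-2-en-1-yl)-4H-1,3-benzodioxin-8-yl pivalate; 10 allylboronic acid pinacol ester
Product: 11 6-allyl-2,2-dimethyl-5-(3-methylbut-2-en-1-yl)-4H-1,3-benzodioxin-8-yl pivalate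
Conditions: Pd(PPh3)4 (5 mol %), CsF, THF, 70 °C
Reagents that add atoms: none
Why: Suzuki–Miyaura allylation of the aryl bromide under anhydrous fluoride activation spares the pivalate, and the symmetric allyl group raises no regiochemical question.

Step 8
Reactants: 12 3-hydroxyphenyl benzoate (resorcinol monobenzoate)
Product: 13 2-bromo-5-hydroxyphenyl benzoate
Conditions: N-bromosuccinimide (1.0 equiv), MeCN, −20 → 0 °C
Reagents that add atoms: N-bromosuccinimide, O=C1CCC(=O)N1Br
Why: Electrophilic bromination of a phenol is para-selective here because the free hydroxyl is a far stronger director than the benzoate, which places the halogen on the future chain carbon of ring A with the two oxygens already differentiated.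

Step 9
Reactants: 13 2-bromo-5-hydroxyphenyl benzoate; 14 3-methylbut-2-en-1-ol
Product: 15 2-bromo-5-[(3-methylbut-2-en-1-yl)oxy]phenyl benzoate
Conditions: PPh3, diisopropyl azodicarboxylate, THF, 0 °C → rt
Reagents that add atoms: none
Why: Mitsunobu etherification of the phenol with a primary allylic alcohol runs under neutral conditions, so no phenoxide is formed that could scramble the benzoate.

Step 10
Reactants: 15 2-bromo-5-[(3-methylbut-2-en-1-yl)oxy]phenyl benzoate
Product: 17 4-bromo-6-(2-methylbut-3-en-2-yl)-1,3-phenylene dibenzoate, via phenol 16 (not isolated)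
Conditions: PhNEt2, 185 °C, 2 h; cool to rt, then benzoyl chloride, Et3N, DMAP (cat.)
Reagents that add atoms: benzoyl chloride, O=C(Cl)c1ccccc1
Why: Aromatic Claisen rearrangement ([3,3]-sigmatropic shift, then tautomerisation) should deliver the 1,1-dimethylallyl group to the ortho carbon not flanked by the second oxygen, and benzoylation of the hindered phenol in the same flask blocks abnormal-Claisen and cyclisation pathways.

Step 11
Reactants: 11 6-allyl-2,2-dimethyl-5-(3-methylbut-2-en-1-yl)-4H-1,3-benzodioxin-8-yl pivalate; 17 4-bromo-6-(2-methylbut-3-en-2-yl)-1,3-phenylene dibenzoate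
Product: 19 4-{3-[2,2-dimethyl-5-(3-methylbut-2-en-1-yl)-8-(pivaloyloxy)-4H-1,3-benzodioxin-6-yl]propyl}-6-(2-methylbut-3-en-2-yl)-1,3-phenylene dibenzoate, via B-alkyl-9-BBN adduct 18 (not isolated)
Conditions: 9-BBN (0.95 equiv per 11), THF, 0 °C → rt; then 17, Pd(dppf)Cl2 (5 mol %), anhydrous K3PO4, DMF, 50 °C; ethanolamine work-up
Reagents that add atoms: none
Why: Anti-Markovnikov hydroboration with 9-BBN takes the monosubstituted allyl alkene and not the trisubstituted prenyl alkene, and the B-alkyl Suzuki–Miyaura coupling under anhydrous phosphate (suited to base-sensitive esters) joins the chain to ring A, with 11 in excess over B–H so that no borane is left for the vinyl group of 17.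

Step 12
Reactants: 19 the diarylpropane acetonide described in step 11
Product: 20 4-{3-[4-hydroxy-3-(hydroxymethyl)-2-(3-methylbut-2-en-1-yl)-5-(pivaloyloxy)phenyl]propyl}-6-(2-methylbut-3-en-2-yl)-1,3-phenylene dibenzoate
Conditions: AcOH–H2O–THF (3:1:1), 50 °C
Reagents that add atoms: none
Why: Mild acid hydrolysis of the cyclic ketal releases the salicyl alcohol, while the aryl esters, the prenyl group and the 1,1-dimethylallyl group are stable to aqueous acetic acid.

Step 13
Reactants: 20 the salicyl alcohol described in step 12; 21 2-methylpropene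
Product: 23 4-{3-[2,2-dimethyl-5-(3-methylbut-2-en-1-yl)-8-(pivaloyloxy)chroman-6-yl]propyl}-6-(2-methylbut-3-en-2-yl)-1,3-phenylene dibenzoate, via o-quinone methide 22 (not isolated)
Conditions: 2-methylpropene (condensed, ca. 100 equiv), toluene (0.02 M in 20), 160 °C, sealed steel autoclave
Reagents that add atoms: none
Why: Heating the o-hydroxybenzyl alcohol causes 1,4-dehydration (phenolic hydrogen passed to the benzylic hydroxyl within a hydrogen-bonded six-membered array) to the o-quinone methide 22, whose 1-oxadiene O1=C8a–C4a=C4 is trapped at once by 2-methylpropene in an inverse-electron-demand hetero-Diels–Alder reaction that forms C4–C3 and O1–C2 together and restores the aromaticity of ring B. The closest known reaction type is the thermolysis of salicyl alcohols (or their Mannich bases and acetates) with unactivated 1,1-disubstituted and trisubstituted alkenes to give 2,2-dialkylchromans. The dihydropyran ring closes in an intermolecular, concerted but asynchronous [4+2] cycloaddition with the C4–C3 bond leading, and no stereocentre is created. Regioselectivity (O1 to the carbon that carries both methyl groups) is secured by the polarised transition state, in which positive charge develops on the tertiary carbon of the alkene. Chemoselectivity is secured by the substrate and the stoichiometry: ring A is switched off as a carbon nucleophile by its two benzoates, the 1,1-dimethylallyl vinyl group is monosubstituted and neopentylic, the neighbouring C5 prenyl alkene cannot span C4 and O1 (the adduct would place aromatic C4a at a bridgehead), and the small alkene is used in about hundredfold excess at high dilution of 20, which also holds back dimerisation of 22.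

Step 14
Reactants: 23 the chroman tri-ester described in step 13
Product: 24 Kazinol D, 4-{3-[8-hydroxy-2,2-dimethyl-5-(3-methylbut-2-en-1-yl)chroman-6-yl]propyl}-6-(2-methylbut-3-en-2-yl)benzene-1,3-diol
Conditions: K2CO3 (0.5 equiv), MeOH–THF (degassed), 45 °C; aq. NH4Cl work-up
Reagents that add atoms: none
Why: Base-catalysed transesterification (methanolysis) removes the three aryl esters, which are far more labile than any other function present, and exclusion of air protects the electron-rich polyphenol.

**Compound list**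

1 | 2,3-dihydroxybenzaldehyde | O=Cc1cccc(O)c1O | starting material
2 | 3-(hydroxymethyl)benzene-1,2-diol | OCc1cccc(O)c1O | intermediate
3 | 2,2-dimethyl-4H-1,3-benzodioxin-8-ol | CC1(C)OCc2cccc(O)c2O1 | intermediate
4 | 5-iodo-2,2-dimethyl-4H-1,3-benzodioxin-8-ol | CC1(C)OCc2c(I)ccc(O)c2O1 | intermediate
5 | 5-iodo-2,2-dimethyl-4H-1,3-benzodioxin-8-yl pivalate | CC1(C)OCc2c(I)ccc(OC(=O)C(C)(C)C)c2O1 | intermediate
6 | 6-bromo-5-iodo-2,2-dimethyl-4H-1,3-benzodioxin-8-yl pivalate | CC1(C)OCc2c(I)c(Br)cc(OC(=O)C(C)(C)C)c2O1 | intermediate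
7 | prenyl bromide (1-bromo-3-methylbut-2-ene) | CC(C)=CCBr | starting material
8 | [6-bromo-2,2-dimethyl-8-(pivaloyloxy)-4H-1,3-benzodioxin-5-yl]magnesium chloride | CC1(C)OCc2c([Mg]Cl)c(Br)cc(OC(=O)C(C)(C)C)c2O1 | intermediate
9 | 6-bromo-2,2-dimethyl-5-(3-methylbut-2-en-1-yl)-4H-1,3-benzodioxin-8-yl pivalate | CC(C)=CCc1c(Br)cc(OC(=O)C(C)(C)C)c2OC(C)(C)OCc12 | intermediate
10 | allylboronic acid pinacol ester (2-allyl-4,4,5,5-tetramethyl-1,3,2-dioxaborolane) | C=CCB1OC(C)(C)C(C)(C)O1 | starting material
11 | 6-allyl-2,2-dimethyl-5-(3-methylbut-2-en-1-yl)-4H-1,3-benzodioxin-8-yl pivalate | C=CCc1cc(OC(=O)C(C)(C)C)c2OC(C)(C)OCc2c1CC=C(C)C | intermediate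
12 | 3-hydroxyphenyl benzoate | O=C(Oc1cccc(O)c1)c1ccccc1 | starting material
13 | 2-bromo-5-hydroxyphenyl benzoate | O=C(Oc1cc(O)ccc1Br)c1ccccc1 | intermediate
14 | 3-methylbut-2-en-1-ol | CC(C)=CCO | starting material
15 | 2-bromo-5-[(3-methylbut-2-en-1-yl)oxy]phenyl benzoate | CC(C)=CCOc1ccc(Br)c(OC(=O)c2ccccc2)c1 | intermediate
16 | 2-bromo-5-hydroxy-4-(2-methylbut-3-en-2-yl)phenyl benzoate | C=CC(C)(C)c1cc(Br)c(OC(=O)c2ccccc2)cc1O | intermediate
17 | 4-bromo-6-(2-methylbut-3-en-2-yl)-1,3-phenylene dibenzoate | C=CC(C)(C)c1cc(Br)c(OC(=O)c2ccccc2)cc1OC(=O)c1ccccc1 | intermediate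
18 | 6-[3-(9-borabicyclo[3.3.1]nonan-9-yl)propyl]-2,2-dimethyl-5-(3-methylbut-2-en-1-yl)-4H-1,3-benzodioxin-8-yl pivalate | CC(C)=CCc1c(CCCB2C3CCCC2CCC3)cc(OC(=O)C(C)(C)C)c2OC(C)(C)OCc12 | intermediate
19 | 4-{3-[2,2-dimethyl-5-(3-methylbut-2-en-1-yl)-8-(pivaloyloxy)-4H-1,3-benzodioxin-6-yl]propyl}-6-(2-methylbut-3-en-2-yl)-1,3-phenylene dibenzoate | C=CC(C)(C)c1cc(CCCc2cc(OC(=O)C(C)(C)C)c3OC(C)(C)OCc3c2CC=C(C)C)c(OC(=O)c2ccccc2)cc1OC(=O)c1ccccc1 | intermediate
20 | 4-{3-[4-hydroxy-3-(hydroxymethyl)-2-(3-methylbut-2-en-1-yl)-5-(pivaloyloxy)phenyl]propyl}-6-(2-methylbut-3-en-2-yl)-1,3-phenylene dibenzoate | C=CC(C)(C)c1cc(CCCc2cc(OC(=O)C(C)(C)C)c(O)c(CO)c2CC=C(C)C)c(OC(=O)c2ccccc2)cc1OC(=O)c1ccccc1 | intermediate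
21 | 2-methylpropene | C=C(C)C | starting material
22 | o-quinone methide of 20 (ring B as a 5-methylidene-6-oxocyclohexa-1,3-diene with 1-pivaloyloxy, 3-propyl chain and 4-prenyl) | C=CC(C)(C)c1cc(CCCC2=C(CC=C(C)C)C(=C)C(=O)C(OC(=O)C(C)(C)C)=C2)c(OC(=O)c2ccccc2)cc1OC(=O)c1ccccc1 | intermediate
23 | 4-{3-[2,2-dimethyl-5-(3-methylbut-2-en-1-yl)-8-(pivaloyloxy)chroman-6-yl]propyl}-6-(2-methylbut-3-en-2-yl)-1,3-phenylene dibenzoate | C=CC(C)(C)c1cc(CCCc2cc(OC(=O)C(C)(C)C)c3c(c2CC=C(C)C)CCC(C)(C)O3)c(OC(=O)c2ccccc2)cc1OC(=O)c1ccccc1 | intermediate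
24 | Kazinol D | C=CC(C)(C)c1cc(CCCc2cc(O)c3c(c2CC=C(C)C)CCC(C)(C)O3)c(O)cc1O | target

**Step count and risks**

Total step count: 14. Longest linear sequence: 11 steps (steps 1–7, then 11–14); the ring A branch (steps 8–10) joins at step 11.

Steps most likely to fail:

1. Step 13. The quinone methide may be consumed by bimolecular pathways before 2-methylpropene captures it: cycloaddition to the prenyl alkene of a second molecule, self-dimerisation, or re-addition of water. Acyl migration or ester loss at 160 °C may also erode material, and an ene-type pathway may give the open-chain o-(3-methylbut-3-enyl)phenol isomer. The fallback sets out from 6 and comes back at 23; it moves the same annulation to the alkene-free dihalide, where no internal π-nucleophile competes. Hydrolysis of the acetonide of 6 (aqueous AcOH) gives 5-bromo-2-hydroxy-3-(hydroxymethyl)-4-iodophenyl pivalate F1. Thermolysis with 21 passes through the o-quinone methide F2 and gives 6-bromo-5-iodo-2,2-dimethylchroman-8-yl pivalate F3. Iodine–magnesium exchange gives the arylmagnesium chloride F4, which is prenylated with 7 under copper catalysis to 6-bromo-2,2-dimethyl-5-(3-methylbut-2-en-1-yl)chroman-8-yl pivalate F5. Suzuki–Miyaura allylation with 10 gives 6-allyl-2,2-dimethyl-5-(3-methylbut-2-en-1-yl)chroman-8-yl pivalate F6. Hydroboration with 9-BBN gives the B-alkyl-9-BBN adduct F7, which is coupled with 17 under the conditions of step 11 to give 23.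

2. Step 10. At 185 °C the prenyl ether may cleave, the allyl unit may migrate to the carbon between the two oxygens, or the ortho-(1,1-dimethylallyl)phenol may rearrange further (abnormal Claisen, cyclisation onto the vinyl group) before it is acylated. The fallback sets out from 13 and comes back at 17; it replaces the sigmatropic step by a cross-coupling. Iodination of 13 ortho to the free hydroxyl (N-iodosuccinimide) should give 2-bromo-5-hydroxy-4-iodophenyl benzoate F8. Benzoylation gives 4-bromo-6-iodo-1,3-phenylene dibenzoate F9. An iodide-selective, γ-selective (branched) Suzuki–Miyaura coupling with prenylboronic acid pinacol ester (palladium diacetate with a bulky dialkylbiarylphosphine, K3PO4) should then give 17.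

3. Step 6. Allylic substitution may proceed with transposition and give the 1,1-dimethylallyl isomer, and the ortho-bromoaryl Grignard reagent may lose magnesium halide (aryne formation) on warming. The fallback sets out from 6 and comes back at 9 in one operation: an α-selective palladium-catalysed Suzuki–Miyaura coupling of the aryl iodide with prenylboronic acid pinacol ester, selective for C–I over C–Br, which needs no organomagnesium intermediate and makes no new compound (F0).

**Further compounds**

F1 | step 13 | 5-bromo-2-hydroxy-3-(hydroxymethyl)-4-iodophenyl pivalate | CC(C)(C)C(=O)Oc1cc(Br)c(I)c(CO)c1O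
F2 | step 13 | 3-bromo-4-iodo-5-methylidene-6-oxocyclohexa-1,3-dien-1-yl pivalate (o-quinone methide) | C=C1C(=O)C(OC(=O)C(C)(C)C)=CC(Br)=C1I
F3 | step 13 | 6-bromo-5-iodo-2,2-dimethylchroman-8-yl pivalate | CC1(C)CCc2c(I)c(Br)cc(OC(=O)C(C)(C)C)c2O1
F4 | step 13 | [6-bromo-2,2-dimethyl-8-(pivaloyloxy)chroman-5-yl]magnesium chloride | CC1(C)CCc2c([Mg]Cl)c(Br)cc(OC(=O)C(C)(C)C)c2O1
F5 | step 13 | 6-bromo-2,2-dimethyl-5-(3-methylbut-2-en-1-yl)chroman-8-yl pivalate | CC(C)=CCc1c(Br)cc(OC(=O)C(C)(C)C)c2OC(C)(C)CCc12
F6 | step 13 | 6-allyl-2,2-dimethyl-5-(3-methylbut-2-en-1-yl)chroman-8-yl pivalate | C=CCc1cc(OC(=O)C(C)(C)C)c2OC(C)(C)CCc2c1CC=C(C)C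
F7 | step 13 | 6-[3-(9-borabicyclo[3.3.1]nonan-9-yl)propyl]-2,2-dimethyl-5-(3-methylbut-2-en-1-yl)chroman-8-yl pivalate | CC(C)=CCc1c(CCCB2C3CCCC2CCC3)cc(OC(=O)C(C)(C)C)c2OC(C)(C)CCc12
F8 | step 10 | 2-bromo-5-hydroxy-4-iodophenyl benzoate | O=C(Oc1cc(O)c(I)cc1Br)c1ccccc1
F9 | step 10 | 4-bromo-6-iodo-1,3-phenylene dibenzoate | O=C(Oc1cc(OC(=O)c2ccccc2)c(I)cc1Br)c1ccccc1
F0 | step 6 | none | none
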